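3 questions stand on two flasks, and one quantity carries my answer to them.

common to all: substrate 0.050 M
- gamma: capture agent 1.5 mM; temperature 110 °C; run made earlier
- north-east: capture agent 1.00 mM; at 110 °C throughout; time 20 min
- south-west: capture agent 1.00 mM; at 110 °C until 4.0 min, from then on at 130 °C; time 20 min

gamma run (percent of the substrate charged)

| time / s | target / % | substrate / % |
|---|---|---|
| 10.0 | 0 | 94.0 |
| 15.0 | 0 | 91.7 |
| 25.0 | 0 | 86.5 |
| 40.0 | 1.0 | 80.2 |
| 80.0 | 3.9 | 68.2 |
| 120 | 6.0 | 59.2 |

(standard deviation of a reading: 0.3 percentage points)

- which one finishes higher in amount of target, in percent of the substrate charged ("neither" within 2 percentage points) (north-east / south-west / neither)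
- amount of target at the end, in percent of the substrate charged, north-east
- amount of target at the end, in percent of the substrate charged, south-west

- the earlier runs do not show what temperature does; that part of a forecast is a guess
- no earlier run changes the charge of capture agent; that part of a forecast is a guess

I build the flask up one process at a time. With the main step by itself, substrate turns straight into target, so the gamma run should show as target what it has lost, 40.8% at 120 s. It shows 6.0%. I call the difference the gap in the mass balance: 34.8% there, and 27.9% at 80.0 s.

Next I add the capture agent. Taken one to one, its charge in gamma is 3.00% of the substrate, and the gap is far larger than that. So I take the gap to be an unseen form that feeds the target.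

Then I let the gap empty. Between those two gamma readings the target gains 2.1 percentage points. The gap time is the mean gap divided by the target gained per unit time, 9.95 min. With a scatter of 0.3 points on each reading, it is a reading, not a constant.

Now I join the two ends. Early on, lost substrate enters the gap; late on, the gap drains. Read as second order, gamma's substrate halves in 2.90 min, which leaves 12.7% in north-east at 20 min. Lost substrate then has 1.72 gap times to drain, so 82.1% of it arrives. That gives me 71.7% for north-east, a ceiling, since I count the whole gap as draining. South-west gets 130 °C from 4.0 min; I guess that heat shortens the gap time, so I put south-west higher.

The forecast says south-west, with 17% for north-east and 20% for south-west, holding that the capture agent “evidently removes it stoichiometrically until used up”. My ceiling stands above its north-east number, and we part over the gap.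

North-east ends at 51.7% and south-west at 64.5%, so south-west finishes higher.

    substrate ⇌ open intermediate (K = 0.564, k = 0.257 min⁻¹, Ea = 113 kJ mol⁻¹, ΔH = −24.0 kJ mol⁻¹)
    open intermediate → target (k = 0.235 min⁻¹, Ea = 102 kJ mol⁻¹)
    2 substrate → self-condensation product (k = 1.24 L mol⁻¹ min⁻¹, Ea = 86.0 kJ mol⁻¹)
    open intermediate + capture agent → trapped intermediate (k = 4.81 L mol⁻¹ min⁻¹, Ea = 87.0 kJ mol⁻¹)
    (constants at 110 °C)

Of north-east's gap at 20 min, 37.8%, self-condensation product is 32.6%, and it still stands at 33.5% after 200 min. North-east also still holds 14.8% as substrate and open intermediate. The same north-east flask read at 80 min is 6.03 gap times later, a count made with my scattered gamma reading and so only an estimate. There, nearly all of that has moved on, with 0.203% left as substrate and open intermediate. Its target stands at 65.3%, up 14 points.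

(The numbers in the tables are calculated for substances that don't exist; noise was put on by code.)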